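## The problem

Target 20 is a diester in which two identical (4S,4aR,6S,7R,7aS)-2,4,7-trimethyloctahydro-1H-cyclopenta[c]pyridin-6-yl units are bound through O6 to the two unlike ends of (2E,6E)-2,6-dimethylocta-2,6-dienedioic acid 19. The synthesis therefore needs one bicyclic amino alcohol, made once and used twice, and one C10 diacid. Atoms are numbered as in the bicycle (C1, N2, C3, C4, C4a, C5, C6, C7, C7a), and the same numbers are used for open-chain precursors.

The bicycle is a piperidine and a cyclopentane that share the bond C4a–C7a in a cis fusion. It has five contiguous stereocentres: H4, H4a and H7a lie on one face, and the C7 methyl and O6 lie on the convex face.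

- **Stereocontrol.** C4 can be bought. C7a has to be set against C4 across C4a when the piperidine closes. C4a has to be set against C7a when the cyclopentane closes. C7 is α to a C6 carbonyl and can be left to equilibration. C6 follows from hydride attack on the convex face and one inversion.
- **Fragile groups.** The basic nitrogen binds late transition metals and is carried as a carbamate. The two conjugated esters, above all the 3-methyl-2-enoate end, are open to deconjugation and E/Z isomerisation under base or acyl activation, so the ester bonds should be made last under neutral conditions. The α-branched aldehydes on the way can epimerise.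
- **Enabling feature.** C6 is separated from the fusion carbon C4a only by the methylene C5. A piperidine with C6 as a formyl group on the C7a side chain and C5 as an exocyclic methylene on C4a therefore contains the 4-pentenal C6–C7–C7a–C4a=C5. Rhodium-catalysed hydroacylation can then form C5–C6 with the oxygen already at C6.

## Retrosynthesis

**20 ⇒ 14 + 19.** The two C6–O (alkyl–oxygen) bonds are cut. The acyl–oxygen cut would need the convex alcohol and activation of the enoic acids, which endangers the geometry of the 3-methyl-2-enoate end. Hydride reduction of the C6 ketone is expected to give the concave alcohol 14, so esterification with inversion fits the stereochemistry and keeps the acid as a carboxylate nucleophile. The forward step is a double SN2 at a hindered secondary carbinol beside a tertiary amine.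

**19 ⇒ 18 ⇒ 17 ⇒ 16 ⇒ 15.** Only C–O bonds change. The carbon chain and the (2E) alkene are bought as geranyl acetate 15. The second acid carbon comes from oxidation of the terminal (E)-methyl group to 16, methanolysis to diol 17, and oxidation through dial 18 to 19.

**14 ⇒ 12 (through 13) ⇒ 11.** No skeletal bond is cut. The N-methyl group is read as a reduced methyl carbamate and the C6 alcohol as a reduced ketone, so one hydride reagent serves both, with hydroxy carbamate 13 on the way. Ketone 12 comes from 11 by equilibration of C7, which is the only enolisable stereocentre.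

**11 ⇒ 10.** The C5–C6 bond is cut. A C6–C7 cut would ask for acylation of a C7 anion with no stereochemical gain, and a C4a–C5 cut would need a nucleophile at a fully substituted ring carbon. The C5–C6 cut leaves an aldehyde and an alkene, needs no redox change, and places the carbonyl where the oxygen is wanted. The precursor 10 is monocyclic and has one stereocentre fewer. The forward step must deliver hydrogen to C4a on the face of H7a.

**10 ⇒ 9 ⇒ 8.** After aldehyde-to-ester adjustment, the piperidine bond C4a–C7a is cut, giving the 1,7-enyne 8. A reductive enyne cyclisation installs the exocyclic methylene and the propanoate arm together.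

- The neighbouring C7a–C7 cut (Claisen rearrangement of a 4-(acyloxymethyl)tetrahydropyridine) would be expected to put the new carbon anti to the C4 methyl, giving the 3,5-trans series.
- Cuts at nitrogen would need both stereocentres beforehand.

The forward step must close 6-exo with the C4 methyl and the enoate arm both equatorial.

**8 ⇒ 7 ⇒ 6 ⇒ 4 + 5.** The alkyne carbon C5 is removed by one-carbon homologation of aldehyde 7, which is the oxidation product of alcohol 6. The enoate C7a=C7 is cut by cross metathesis into the N-allyl carbamate 4 and methyl methacrylate 5. N-alkylation with a γ-bromo enoate would need a strong base on a carbamate and a regioisomerically clean bromide, and is avoided.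

**4 ⇒ 3 ⇒ 1 + 2.** The carbamate C–N bond and the C3–N bond are cut, leading to the chiral bromo alcohol 1, which carries C4, and allylamine 2.

## Roads not taken

**Alternative 1:** Both rings are cut at once (C4a–C7a, C5–C6, C6–C7), leading to the acyclic enyne methyl [(2E)-but-2-en-1-yl][(2S)-2-methylbut-3-yn-1-yl]carbamate A1. Forward, Co2(CO)8 and N-methylmorpholine N-oxide would effect a Pauson–Khand reaction to the enone methyl (4S,7R,7aR)-4,7-dimethyl-6-oxo-1,3,4,6,7,7a-hexahydro-2H-cyclopenta[c]pyridine-2-carboxylate A2.

- Merits: three bonds and two rings form in one step. The (E)-alkene geometry transfers to the trans relation of H7 and H7a, so no equilibration is needed. Hydrogenation of A2 from the open face should set C4a reliably and give 12. A1 is some three steps shorter to make than 10.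
- Weak points: Pauson–Khand closures of 1,7-enynes with an internal disubstituted alkene are markedly less efficient than those of 1,6-enynes. Cobalt is used stoichiometrically. The C4/C7a relation is set in the cobaltacycle with the same 1,3-uncertainty as in the chosen plan.
- Comparison: in brevity and in security at C4a and C7 this road is better. The chosen plan sets against it a piperidine closure onto an activated alkene and a catalytic, redox-neutral cyclopentanone closure. It also keeps the hydrogenation of an enone of the A2 type in reserve as its fallback.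

**Alternative 2:** The C1–C7a bond is cut, leading to the amino cyclopentenol (4S)-2-methyl-4-[(2S)-1-(methylamino)propan-2-yl]cyclopent-2-en-1-ol A3 (either carbinol epimer). Forward, formaldehyde would give an N-methyl iminium ion that is attacked by C7a. The tertiary C7 cation would be discharged by a 1,2-hydride shift from C6, giving (4S,4aR,7R,7aS)-2,4,7-trimethyloctahydro-6H-cyclopenta[c]pyridin-6-one A4.

- Merits: no protecting group is needed, the N-methyl group and the C6 ketone arrive together, and the tether enforces the cis fusion. From A4 only a ketone reduction separates the route from 14.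
- Weak points: A3 has adjacent ring and side-chain stereocentres (C4a, C4) with no simple source. The free cation can also lose a proton toward C7a or the methyl group. C7 would probably emerge with the concave methyl and need equilibration.
- Comparison: with A3 in hand this road would be shorter than the chosen one. The chosen plan offers precursors that come from a commercial chiral C4 unit by routine steps, and a ring closure through a defined organometallic pathway instead of the partitioning of a cation.

**Alternative 3:** The C4–C4a bond is cut, leading to the alkynyl enone methyl {[(1S,5R)-5-methyl-4-oxocyclopent-2-en-1-yl]methyl}(prop-2-yn-1-yl)carbamate A5. Forward, Ni(cod)2 (zerovalent nickel), PPh3 and Et2Zn would couple the alkyne with the enone β-carbon to give methyl (4aS,7R,7aS)-7-methyl-4-methylidene-6-oxooctahydro-2H-cyclopenta[c]pyridine-2-carboxylate A6. Hydrogenation of the methylidene from the convex face would then lead to 12.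

- Merits: this reductive cyclisation type is well established for alkynyl enones. The cis fusion is forced by the tether. C7 and C7a are trans on the cyclopentenone from the start.
- Weak points: A5 must be made enantiopure over several steps. C4 is created last by a hydrogenation whose facial selectivity has to be right. Nickel is used in large amount, and ethyl transfer from zinc competes with the reductive course.
- Comparison: at the ring fusion this road is at least as secure as the chosen plan and probably more so. The chosen plan buys C4 instead of making it late, and needs no enantiopure cyclopentenone.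

Key step: step 8

Assumption: compounds 9, 10 and 11 are carried as mixtures of the two epimers at C7, because step 6 is not expected to control this centre; it becomes a single configuration in step 9.

## Route

Step 1
Reactants: 1 (2S)-3-bromo-2-methylpropan-1-ol; 2 prop-2-en-1-amine
Product: 3 (2R)-2-methyl-3-(prop-2-en-1-ylamino)propan-1-ol
Conditions: 2 (6 equiv), EtOH, 60 °C, sealed vessel; aq. NaOH work-up
Reagents that add atoms: none
Why: SN2 displacement of a primary bromide by an amine in excess, which suppresses double alkylation; the stereocentre is not touched (the descriptor changes only because the priorities change).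

Step 2
Reactants: 3 (2R)-2-methyl-3-(prop-2-en-1-ylamino)propan-1-ol
Product: 4 methyl [(2R)-3-hydroxy-2-methylpropyl](prop-2-en-1-yl)carbamate
Conditions: ClCO2Me (1.1 equiv), NaHCO3, CH2Cl2/H2O, 0 °C
Reagents that add atoms: methyl chloroformate, COC(=O)Cl
Why: Schotten–Baumann N-acylation; the secondary amine reacts far faster than the primary alcohol, and the carbamate carbon later becomes the N-methyl carbon.

Step 3
Reactants: 4 methyl [(2R)-3-hydroxy-2-methylpropyl](prop-2-en-1-yl)carbamate; 5 methyl 2-methylprop-2-enoate
Product: 6 methyl (2E)-4-{[(2R)-3-hydroxy-2-methylpropyl](methoxycarbonyl)amino}-2-methylbut-2-enoate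
Conditions: 5 (10 equiv), second-generation Grubbs catalyst RuCl2(=CHPh)(H2IMes)(PCy3) (5 mol %), CH2Cl2, 40 °C
Reagents that add atoms: none
Why: Olefin cross metathesis of a terminal N-allyl carbamate with a methacrylate; the trisubstituted enoate should form as the (E)-isomer under thermodynamic control, and the free alcohol is tolerated.

Step 4
Reactants: 6 methyl (2E)-4-{[(2R)-3-hydroxy-2-methylpropyl](methoxycarbonyl)amino}-2-methylbut-2-enoate
Product: 7 methyl (2E)-4-{(methoxycarbonyl)[(2R)-2-methyl-3-oxopropyl]amino}-2-methylbut-2-enoate
Conditions: Dess–Martin periodinane (1.2 equiv), CH2Cl2, 0 °C to 25 °C; used at once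
Reagents that add atoms: none
Why: Dess–Martin oxidation under neutral conditions, chosen so that the α-stereocentre of the aldehyde is not epimerised.

Step 5
Reactants: 7 methyl (2E)-4-{(methoxycarbonyl)[(2R)-2-methyl-3-oxopropyl]amino}-2-methylbut-2-enoate
Product: 8 methyl (2E)-4-{(methoxycarbonyl)[(2S)-2-methylbut-3-yn-1-yl]amino}-2-methylbut-2-enoate
Conditions: dimethyl (1-diazo-2-oxopropyl)phosphonate (1.3 equiv), K2CO3 (2 equiv), MeOH, 0 °C to 25 °C
Reagents that add atoms: dimethyl (1-diazo-2-oxopropyl)phosphonate, COP(=O)(OC)C(=[N+]=[N-])C(C)=O
Why: Seyferth–Gilbert homologation with the Ohira–Bestmann reagent, the usual choice for α-branched aldehydes because addition of the diazophosphonate anion outruns enolisation; the methyl esters cannot transesterify in MeOH.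

Step 6
Reactants: 8 methyl (2E)-4-{(methoxycarbonyl)[(2S)-2-methylbut-3-yn-1-yl]amino}-2-methylbut-2-enoate
Product: 9 methyl (3R,5S)-3-[(2RS)-1-methoxy-1-oxopropan-2-yl]-5-methyl-4-methylidenepiperidine-1-carboxylate
Conditions: Pd2(dba)3·CHCl3 (2.5 mol %), P(o-tol)3 (10 mol %), AcOH (2 equiv), Et3SiH (3 equiv), toluene, 25 to 50 °C
Reagents that add atoms: none
Why: Palladium hydride reductive cyclisation of a 1,7-enyne: AcOH and zerovalent palladium give a divalent palladium hydride that adds to the alkyne with palladium on the inner carbon, 6-exo insertion of the enoate forms C4a–C7a, and the palladium enolate is cleaved by AcOH and silane. C7a should be set in a chair-like transition state with the C4 methyl and the enoate arm both equatorial (3,5-cis); C7 is not controlled.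

Step 7
Reactants: 9 methyl (3R,5S)-3-[(2RS)-1-methoxy-1-oxopropan-2-yl]-5-methyl-4-methylidenepiperidine-1-carboxylate
Product: 10 methyl (3S,5R)-3-methyl-4-methylidene-5-[(2RS)-1-oxopropan-2-yl]piperidine-1-carboxylate
Conditions: iBu2AlH (1.1 equiv), CH2Cl2, −78 °C; MeOH, then aq. potassium sodium tartrate
Reagents that add atoms: none
Why: Partial reduction of a methyl ester; the aluminium hemiacetal of the α-branched ester is stable at −78 °C and the carbamate is not attacked at this temperature.

Step 8
Reactants: 10 methyl (3S,5R)-3-methyl-4-methylidene-5-[(2RS)-1-oxopropan-2-yl]piperidine-1-carboxylate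
Product: 11 methyl (4S,4aR,7RS,7aS)-4,7-dimethyl-6-oxooctahydro-2H-cyclopenta[c]pyridine-2-carboxylate
Conditions: RhCl(PPh3)3 (0.3 equiv), degassed CH2Cl2, 25 °C
Reagents that add atoms: none
Why: The formyl C–H bond of 10 adds oxidatively to monovalent rhodium to give an acyl hydride of trivalent rhodium; the hydride then migrates to the ring carbon C4a of the coordinated methylidene while rhodium takes C5, and reductive elimination from the six-membered acyl–alkyl rhodacycle forms C5–C6 and returns monovalent rhodium. The closest known reaction type is the RhCl(PPh3)3-mediated cyclisation of 3,4-disubstituted 4-pentenals to 3,4-disubstituted cyclopentanones, of which 10 is a ring-tied case. The cyclopentanone closes in a formally 5-endo-trig sense, which is possible because the bond comes from reductive elimination within the rhodacycle and not from direct attack on the alkene. The only new stereocentre is C4a, and it is set by the face on which the hydride arrives. With the C4 methyl and the C7a side chain both equatorial, the acyl rhodium reaches C5 most easily from the rotamer in which C6 lies between C4a and the axial H7a, so the hydride should enter C4a on the face of H7a and H4, anti to the C4 methyl; this gives the cis fusion, which is also the sense favoured by neutral RhCl(PPh3)3 in open-chain cases. The (7R)-epimer of 10 has its methyl in the least crowded position of this rotamer and is the better matched of the two. The step needs cis fusion and ring closure ahead of decarbonylation: the 1,1-disubstituted alkene, the branch at C7 and the non-coordinating carbamate nitrogen serve the second, and the conformational bias serves the first.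

Step 9
Reactants: 11 methyl (4S,4aR,7RS,7aS)-4,7-dimethyl-6-oxooctahydro-2H-cyclopenta[c]pyridine-2-carboxylate
Product: 12 methyl (4S,4aR,7R,7aS)-4,7-dimethyl-6-oxooctahydro-2H-cyclopenta[c]pyridine-2-carboxylate
Conditions: NaOMe (0.2 equiv), MeOH, 25 °C
Reagents that add atoms: none
Why: Base-mediated epimerisation through the enolate; C7 is the only enolisable stereocentre, and the methyl group should settle on the convex face, trans to C1, which is the configuration of the target.

Step 10
Reactants: 12 methyl (4S,4aR,7R,7aS)-4,7-dimethyl-6-oxooctahydro-2H-cyclopenta[c]pyridine-2-carboxylate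
Product: 14 (4S,4aR,6R,7R,7aS)-2,4,7-trimethyloctahydro-1H-cyclopenta[c]pyridin-6-ol, via hydroxy carbamate 13 (not isolated)
Conditions: LiAlH4 (5 equiv), THF, −40 °C to 0 °C, then 65 °C; water and aq. NaOH work-up
Reagents that add atoms: none
Why: Hydride reduction in two stages in one flask: in the cold the small hydride should add to the ketone from the convex face, since the piperidine ring covers the concave face, giving the concave alcohol 13; at reflux the methyl carbamate is reduced to the N-methyl group.

Step 11
Reactants: 15 (2E)-3,7-dimethylocta-2,6-dien-1-yl acetate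
Product: 16 (2E,6E)-8-hydroxy-3,7-dimethylocta-2,6-dien-1-yl acetate
Conditions: SeO2 (0.1 equiv), t-BuOOH (3 equiv), salicylic acid (0.1 equiv), CH2Cl2, 25 °C
Reagents that add atoms: tert-butyl hydroperoxide, CC(C)(C)OO (the oxygen atom is passed on through selenium dioxide, O=[Se]=O)
Why: Selenium dioxide allylic oxidation (ene reaction, then 2,3-sigmatropic shift), which is selective for the (E)-methyl group of the terminal trisubstituted alkene; the alkene next to the acetate is deactivated.

Step 12
Reactants: 16 (2E,6E)-8-hydroxy-3,7-dimethylocta-2,6-dien-1-yl acetate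
Product: 17 (2E,6E)-2,6-dimethylocta-2,6-diene-1,8-diol
Conditions: K2CO3 (0.2 equiv), MeOH, 25 °C
Reagents that add atoms: none
Why: Base-catalysed transesterification of an acetate with methanol.

Step 13
Reactants: 17 (2E,6E)-2,6-dimethylocta-2,6-diene-1,8-diol
Product: 18 (2E,6E)-2,6-dimethylocta-2,6-dienedial
Conditions: MnO2 (20 equiv), CH2Cl2, 25 °C
Reagents that add atoms: none
Why: Manganese dioxide oxidation of allylic alcohols; it stops at the enal and should leave both alkene geometries unchanged.

Step 14
Reactants: 18 (2E,6E)-2,6-dimethylocta-2,6-dienedial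
Product: 19 (2E,6E)-2,6-dimethylocta-2,6-dienedioic acid
Conditions: NaClO2, NaH2PO4, 2-methylbut-2-ene, t-BuOH/H2O, 25 °C
Reagents that add atoms: sodium chlorite, [Na+].[O-]Cl=O
Why: Pinnick oxidation, which converts enals to enoic acids without touching or isomerising the alkenes; the hypochlorous acid formed is trapped by 2-methylbut-2-ene.

Step 15
Reactants: 14 (4S,4aR,6R,7R,7aS)-2,4,7-trimethyloctahydro-1H-cyclopenta[c]pyridin-6-ol; 19 (2E,6E)-2,6-dimethylocta-2,6-dienedioic acid
Product: 20 bis[(4S,4aR,6S,7R,7aS)-2,4,7-trimethyloctahydro-1H-cyclopenta[c]pyridin-6-yl] (2E,6E)-2,6-dimethylocta-2,6-dienedioate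
Conditions: 14 (2.3 equiv), 19 (1 equiv), PPh3 (3 equiv), DIAD (3 equiv), THF, 0 °C to 25 °C
Reagents that add atoms: none
Why: Twofold Mitsunobu esterification; each carboxylate displaces the activated concave C6 oxygen by SN2 from the open convex face, so C6 is inverted to the (6S) configuration. The acids react as carboxylates, which keeps the enoate geometries safe.

## Compound list

1 | (2S)-3-bromo-2-methylpropan-1-ol | C[C@@H](CO)CBr | starting material
2 | prop-2-en-1-amine | C=CCN | starting material
3 | (2R)-2-methyl-3-(prop-2-en-1-ylamino)propan-1-ol | C=CCNC[C@H](CO)C | intermediate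
4 | methyl [(2R)-3-hydroxy-2-methylpropyl](prop-2-en-1-yl)carbamate | C=CCN(C(=O)OC)C[C@H](CO)C | intermediate
5 | methyl 2-methylprop-2-enoate | C=C(C)C(=O)OC | starting material
6 | methyl (2E)-4-{[(2R)-3-hydroxy-2-methylpropyl](methoxycarbonyl)amino}-2-methylbut-2-enoate | COC(=O)/C(C)=C/CN(C(=O)OC)C[C@H](CO)C | intermediate
7 | methyl (2E)-4-{(methoxycarbonyl)[(2R)-2-methyl-3-oxopropyl]amino}-2-methylbut-2-enoate | COC(=O)/C(C)=C/CN(C(=O)OC)C[C@H](C=O)C | intermediate
8 | methyl (2E)-4-{(methoxycarbonyl)[(2S)-2-methylbut-3-yn-1-yl]amino}-2-methylbut-2-enoate | COC(=O)/C(C)=C/CN(C(=O)OC)C[C@H](C#C)C | intermediate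
9 | methyl (3R,5S)-3-[(2RS)-1-methoxy-1-oxopropan-2-yl]-5-methyl-4-methylidenepiperidine-1-carboxylate (both epimers at the side-chain carbon C7) | COC(=O)C(C)[C@H]1CN(C(=O)OC)C[C@@H](C)C1=C | intermediate
10 | methyl (3S,5R)-3-methyl-4-methylidene-5-[(2RS)-1-oxopropan-2-yl]piperidine-1-carboxylate (both epimers at C7) | O=CC(C)[C@H]1CN(C(=O)OC)C[C@@H](C)C1=C | intermediate
11 | methyl (4S,4aR,7RS,7aS)-4,7-dimethyl-6-oxooctahydro-2H-cyclopenta[c]pyridine-2-carboxylate (both epimers at C7) | O=C1C[C@H]2[C@H](CN(C(=O)OC)C[C@H]2C)C1C | intermediate
12 | methyl (4S,4aR,7R,7aS)-4,7-dimethyl-6-oxooctahydro-2H-cyclopenta[c]pyridine-2-carboxylate | O=C1C[C@H]2[C@H](CN(C(=O)OC)C[C@H]2C)[C@H]1C | intermediate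
13 | methyl (4S,4aR,6R,7R,7aS)-6-hydroxy-4,7-dimethyloctahydro-2H-cyclopenta[c]pyridine-2-carboxylate | O[C@@H]1C[C@H]2[C@H](CN(C(=O)OC)C[C@H]2C)[C@H]1C | intermediate (not isolated)
14 | (4S,4aR,6R,7R,7aS)-2,4,7-trimethyloctahydro-1H-cyclopenta[c]pyridin-6-ol | O[C@@H]1C[C@H]2[C@H](CN(C)C[C@H]2C)[C@H]1C | intermediate
15 | (2E)-3,7-dimethylocta-2,6-dien-1-yl acetate | CC(C)=CCC/C(C)=C/COC(C)=O | starting material
16 | (2E,6E)-8-hydroxy-3,7-dimethylocta-2,6-dien-1-yl acetate | CC(=O)OC/C=C(\C)CC/C=C(\C)CO | intermediate
17 | (2E,6E)-2,6-dimethylocta-2,6-diene-1,8-diol | OC/C=C(\C)CC/C=C(\C)CO | intermediate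
18 | (2E,6E)-2,6-dimethylocta-2,6-dienedial | O=C/C=C(\C)CC/C=C(\C)C=O | intermediate
19 | (2E,6E)-2,6-dimethylocta-2,6-dienedioic acid | OC(=O)/C=C(\C)CC/C=C(\C)C(=O)O | intermediate
20 | bis[(4S,4aR,6S,7R,7aS)-2,4,7-trimethyloctahydro-1H-cyclopenta[c]pyridin-6-yl] (2E,6E)-2,6-dimethylocta-2,6-dienedioate | C/C(=C\C(=O)O[C@H]1C[C@H]2[C@H](CN(C)C[C@H]2C)[C@H]1C)CC/C=C(\C)C(=O)O[C@H]1C[C@H]2[C@H](CN(C)C[C@H]2C)[C@H]1C | target

## Step count and risks

Total step count: 15. Longest linear sequence: 11 steps (steps 1 to 10 and step 15); the diacid branch (steps 11 to 14) joins at step 15.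

**Step 8 (key step).**
- Risk: delivery of the hydride to the other face of C4a, above all from the (7S)-epimer of 10, which lacks the matched rotamer. Loss of carbon monoxide from the acyl rhodium would also consume rhodium.
- Fallback: it sets out from 11 as it leaves step 8, however the ring fusion has turned out, and comes back at 11.
  - Kinetic enolisation toward C5 with lithium diisopropylamide and Me3SiCl at −78 °C would give the silyl enol ether methyl (4S,7aS)-4,7-dimethyl-6-[(trimethylsilyl)oxy]-1,3,4,4a,7,7a-hexahydro-2H-cyclopenta[c]pyridine-2-carboxylate F1.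
  - Saegusa–Ito dehydrogenation with Pd(OAc)2 in MeCN would remove H4a and give the enone methyl (4S,7aR)-4,7-dimethyl-6-oxo-1,3,4,6,7,7a-hexahydro-2H-cyclopenta[c]pyridine-2-carboxylate F2.
  - Hydrogenation (H2, Pd/C, EtOAc) should occur from the face of H7a and H4, which is not covered by C1 and the C4 methyl, and return cis-fused 11.
  - C4a is then set by heterogeneous hydrogenation and no longer by rhodium.

**Step 6.**
- Risk: interception of the vinyl palladium by silane before the slower 6-exo insertion, which amounts to simple reduction of the alkyne. Facial selectivity at C7a may also be weak, because the equatorial preference of the C4 methyl in the chair-like transition state is small.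
- Fallback: it sets out from 8 and comes back at 9.
  - A tin-radical enyne cyclisation (Bu3SnH added slowly, AIBN, benzene, 80 °C) would add the stannyl radical to the terminal alkyne carbon and close the vinyl radical 6-exo on the enoate, giving methyl (3R,5S)-3-[(2RS)-1-methoxy-1-oxopropan-2-yl]-5-methyl-4-[(tributylstannyl)methylidene]piperidine-1-carboxylate F3.
  - Protodestannylation with TsOH·H2O in CH2Cl2 would give 9.
  - A 3,5-trans isomer, if formed by either method, would be removed by chromatography at the stage of 9.

**Step 5.**
- Risk: base-induced migration of the enoate double bond toward nitrogen, addition of methoxide to the enoate, or partial epimerisation next to the aldehyde during the homologation in K2CO3/MeOH.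
- Fallback: it sets out from 4 and comes back at 8, and keeps the enoate away from the basic step.
  - Dess–Martin oxidation of 4 would give methyl [(2R)-2-methyl-3-oxopropyl](prop-2-en-1-yl)carbamate F4.
  - The Ohira–Bestmann reagent would give methyl [(2S)-2-methylbut-3-yn-1-yl](prop-2-en-1-yl)carbamate F5.
  - Lemieux–Johnson cleavage of the allyl alkene (OsO4 cat., NaIO4, 2,6-lutidine, dioxane/H2O), which leaves the alkyne alone, would give methyl [(2S)-2-methylbut-3-yn-1-yl](2-oxoethyl)carbamate F6.
  - A Wittig reaction with methyl 2-(triphenylphosphoranylidene)propanoate in CH2Cl2 would give the (E)-enoate 8.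

**Step 15.**
- Risk: incomplete esterification of the second carboxyl group, and elimination or partial retention at the hindered C6 with the weakly acidic enoic acids.
- Fallback: it sets out from 14 and comes back at 20.
  - A Mitsunobu reaction with the more acidic 4-nitrobenzoic acid (PPh3, DIAD, THF) would give the inverted ester (4S,4aR,6S,7R,7aS)-2,4,7-trimethyloctahydro-1H-cyclopenta[c]pyridin-6-yl 4-nitrobenzoate F7.
  - Methanolysis (K2CO3, MeOH) would give the convex alcohol (4S,4aR,6S,7R,7aS)-2,4,7-trimethyloctahydro-1H-cyclopenta[c]pyridin-6-ol F8.
  - Carbodiimide esterification of F8 with 19 (EDC·HCl, DMAP, CH2Cl2), with retention at C6, would give 20.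

## Further compounds

F1 | step 8 | methyl (4S,7aS)-4,7-dimethyl-6-[(trimethylsilyl)oxy]-1,3,4,4a,7,7a-hexahydro-2H-cyclopenta[c]pyridine-2-carboxylate (C4a and C7 unassigned) | C[Si](C)(C)OC1=CC2[C@H](CN(C(=O)OC)C[C@H]2C)C1C
F2 | step 8 | methyl (4S,7aR)-4,7-dimethyl-6-oxo-1,3,4,6,7,7a-hexahydro-2H-cyclopenta[c]pyridine-2-carboxylate (both epimers at C7) | O=C1C=C2[C@H](CN(C(=O)OC)C[C@H]2C)C1C
F3 | step 6 | methyl (3R,5S)-3-[(2RS)-1-methoxy-1-oxopropan-2-yl]-5-methyl-4-[(tributylstannyl)methylidene]piperidine-1-carboxylate | COC(=O)C(C)[C@H]1CN(C(=O)OC)C[C@@H](C)C1=C[Sn](CCCC)(CCCC)CCCC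
F4 | step 5 | methyl [(2R)-2-methyl-3-oxopropyl](prop-2-en-1-yl)carbamate | C=CCN(C(=O)OC)C[C@H](C=O)C
F5 | step 5 | methyl [(2S)-2-methylbut-3-yn-1-yl](prop-2-en-1-yl)carbamate | C=CCN(C(=O)OC)C[C@H](C#C)C
F6 | step 5 | methyl [(2S)-2-methylbut-3-yn-1-yl](2-oxoethyl)carbamate | O=CCN(C(=O)OC)C[C@H](C#C)C
F7 | step 15 | (4S,4aR,6S,7R,7aS)-2,4,7-trimethyloctahydro-1H-cyclopenta[c]pyridin-6-yl 4-nitrobenzoate | O=C(O[C@H]1C[C@H]2[C@H](CN(C)C[C@H]2C)[C@H]1C)c1ccc(cc1)[N+](=O)[O-]
F8 | step 15 | (4S,4aR,6S,7R,7aS)-2,4,7-trimethyloctahydro-1H-cyclopenta[c]pyridin-6-ol | O[C@H]1C[C@H]2[C@H](CN(C)C[C@H]2C)[C@H]1C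
A1 | alternative 1 | methyl [(2E)-but-2-en-1-yl][(2S)-2-methylbut-3-yn-1-yl]carbamate | C/C=C/CN(C(=O)OC)C[C@H](C#C)C
A2 | alternative 1 | methyl (4S,7R,7aR)-4,7-dimethyl-6-oxo-1,3,4,6,7,7a-hexahydro-2H-cyclopenta[c]pyridine-2-carboxylate | O=C1C=C2[C@H](CN(C(=O)OC)C[C@H]2C)[C@H]1C
A3 | alternative 2 | (4S)-2-methyl-4-[(2S)-1-(methylamino)propan-2-yl]cyclopent-2-en-1-ol | CNC[C@@H](C)[C@H]1CC(O)C(C)=C1
A4 | alternative 2 | (4S,4aR,7R,7aS)-2,4,7-trimethyloctahydro-6H-cyclopenta[c]pyridin-6-one | O=C1C[C@H]2[C@H](CN(C)C[C@H]2C)[C@H]1C
A5 | alternative 3 | methyl {[(1S,5R)-5-methyl-4-oxocyclopent-2-en-1-yl]methyl}(prop-2-yn-1-yl)carbamate | C#CCN(C(=O)OC)C[C@H]1C=CC(=O)[C@@H]1C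
A6 | alternative 3 | methyl (4aS,7R,7aS)-7-methyl-4-methylidene-6-oxooctahydro-2H-cyclopenta[c]pyridine-2-carboxylate | O=C1C[C@H]2[C@H](CN(C(=O)OC)CC2=C)[C@H]1C
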